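**Retrosynthetic overview**
1. The target is a C2-symmetric head-to-tail dimer. Cutting both C11–C15′ bonds gives two identical cross-conjugated trienone esters, released from a tertiary acetate; the 12-membered ring is closed last by a stepwise anionic, iodide-relay [6+6] union.
2. In the monomer, the C7 side chain comes from a pyruvate aldol and C15 from methylenation of the C4 ketone.
3. The six-membered ring comes from a stepwise [4+2] annulation of a 1,2,4-trioxygenated diene onto 4-methylbicyclo[3.1.0]hex-3-en-2-one; addition anti to the cyclopropane sets C10.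
4. The cyclopropane-fused cyclopentenone comes from ring contraction of (R)-4-(mesyloxy)cyclohex-2-enone (transannular enolate displacement), followed by β-methylation.
5. Ring order: cyclopropane + five-membered ring (ring contraction), then six-membered ring (annulation), then 12-membered ring (dimerisation).

Assumption: (R)-4-hydroxycyclohex-2-en-1-one is taken as a commercial, enantiopure starting material.
Naming note: tricyclic compounds use lindenane numbering (cyclopropane C1–C2–C3; C4 bears C15; six-membered ring C5–C10; C7 bears C11 with ester C12 and methyl C13; C14 on C10). β is the face of C14; ξ marks an epimer mixture that disappears later.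

**Step 1**
Reactants: 1 (R)-4-hydroxycyclohex-2-en-1-one
Product: 2 (R)-4-oxocyclohex-2-en-1-yl methanesulfonate
Conditions: Ms2O, 2,6-lutidine, CH2Cl2, −30 °C (used cold, without storage)
Reagents that add atoms: methanesulfonic anhydride CS(=O)(=O)OS(C)(=O)=O
Why: O-sulfonylation with the anhydride (no chloride present to displace the allylic sulfonate) leaves the carbinol stereocentre untouched; standard mesylation.

**Step 2**
Reactants: 2 (R)-4-oxocyclohex-2-en-1-yl methanesulfonate
Product: 4 (1S,5S)-bicyclo[3.1.0]hex-3-en-2-one, via lithium dienolate 3 (not isolated)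
Conditions: LDA (1.05 equiv), THF, −78 → −20 °C
Reagents that add atoms: none
Why: Kinetic α′-deprotonation gives the cross-conjugated dienolate, whose α′-carbon displaces the allylic mesylate across the ring (3-exo-tet SN2, inversion), so the six-membered enone contracts to the cyclopropane-fused cyclopentenone and the carbinol chirality is transferred stereospecifically to both cyclopropane carbons; ring contraction by transannular 1,3-elimination (the enolate step of a Favorskii-type process).

**Step 3**
Reactants: 4 (1S,5S)-bicyclo[3.1.0]hex-3-en-2-one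
Product: 6 (1S,5R)-4-methylbicyclo[3.1.0]hex-3-en-2-one, via lithium enolate 5 (not isolated)
Conditions: Me2CuLi (from MeLi, CuI), Et2O, −78 °C; then t-BuN=S(Ph)Cl, THF, −78 °C → rt
Reagents that add atoms: lithium dimethylcuprate [Li+].C[Cu-]C
Why: Gilman conjugate addition places the methyl on the β-carbon (anti to the cyclopropane, irrelevant later) and the enolate is dehydrogenated in the same flask with Mukaiyama's sulfinimidoyl chloride, which can only give the 3,4-alkene because the other α-carbon is the cyclopropane bridgehead; one-pot β-alkylation of an enone.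

**Step 4**
Reactants: 7 (E)-4-methoxybut-3-en-2-one
Product: 10 (E)-1-[(tert-butyldimethylsilyl)oxy]-4-methoxybut-3-en-2-one, via potassium enolate 8 (not isolated), via potassium alkoxide 9 (not isolated)
Conditions: KHMDS, THF, −78 °C; 2-(phenylsulfonyl)-3-phenyloxaziridine, −78 °C; then TBSCl, −78 → 0 °C
Reagents that add atoms: 2-(phenylsulfonyl)-3-phenyloxaziridine O=S(=O)(N1OC1c1ccccc1)c1ccccc1; tert-butyldimethylsilyl chloride CC(C)(C)[Si](C)(C)Cl
Why: Enolisation is only possible at the methyl group, the Davis oxaziridine hydroxylates the enolate, and the primary alkoxide is silylated before it can cyclise onto the β-methoxy enone; enolate α-hydroxylation followed by O-silylation.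

**Step 5**
Reactants: 10 (E)-1-[(tert-butyldimethylsilyl)oxy]-4-methoxybut-3-en-2-one
Product: 11 (1Z,3E)-1,2-bis[(tert-butyldimethylsilyl)oxy]-4-methoxybuta-1,3-diene
Conditions: TBSOTf, Et3N, Et2O, 0 °C
Reagents that add atoms: tert-butyldimethylsilyl triflate CC(C)(C)[Si](C)(C)OS(=O)(=O)C(F)(F)F
Why: Soft enolisation can only go toward the silyloxy-bearing CH2 and gives the Z-enediol bis-silyl ether, an oxygenated Danishefsky-type diene; silyl enol ether formation.

**Step 6**
Reactants: 6 (1S,5R)-4-methylbicyclo[3.1.0]hex-3-en-2-one; 11 (1Z,3E)-1,2-bis[(tert-butyldimethylsilyl)oxy]-4-methoxybuta-1,3-diene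
Product: 12 8,9β-bis(tert-butyldimethylsilyloxy)-6ξ-methoxy-5βH-11,12,13,15-tetranorlinden-7-en-4-one
Conditions: Tf2NH (5 mol%), CH2Cl2, −78 → −40 °C; Et3N quench
Reagents that add atoms: none
Why: The silyl triflimide formed in situ activates the enone and the diene adds stepwise (Mukaiyama–Michael, then closure of the silyl enol ether onto the oxocarbenium ion, a formal [4+2] suited to hindered partners): the nucleophilic silyloxy-bearing terminus bonds to the β-carbon from the face opposite the cyclopropane, which makes C10 quaternary with its methyl syn to the cyclopropane CH2, the ring fusion is necessarily cis, and C9 epimers converge in step 8.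

**Step 7**
Reactants: 12 8,9β-bis(tert-butyldimethylsilyloxy)-6ξ-methoxy-5βH-11,12,13,15-tetranorlinden-7-en-4-one
Product: 13 8,9β-bis(tert-butyldimethylsilyloxy)-6ξ-methoxy-5βH-11,12,13-trinorlindena-4(15),7-diene
Conditions: Cp2TiMe2, toluene, 70 °C, dark
Reagents that add atoms: dimethyltitanocene C[Ti](C)(C1C=CC=C1)C1C=CC=C1
Why: The non-basic Petasis reagent methylenates the hindered, enolisable cyclopropyl ketone without the β-elimination of methoxide that an ylide base would trigger, and it leaves the silyl enol ether intact; titanium carbene olefination.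

**Step 8**
Reactants: 13 8,9β-bis(tert-butyldimethylsilyloxy)-6ξ-methoxy-5βH-11,12,13-trinorlindena-4(15),7-diene; 14 methyl pyruvate
Product: 17 methyl 9β-(tert-butyldimethylsilyloxy)-11ξ-hydroxy-8-oxolindena-4,6-dien-12-oate, via aldol adduct 15 (not isolated), via exo-methylene enone 16 (not isolated)
Conditions: methyl pyruvate·TiCl4 (premixed), CH2Cl2, −78 °C; aqueous work-up; then DBU, CH2Cl2, 0 °C → rt
Reagents that add atoms: none
Why: The Mukaiyama aldol of the silyl enol ether with the pre-complexed α-keto ester puts the side chain on C7 regiospecifically (premixing keeps free TiCl4 from ionising the allylic methoxy group); DBU then eliminates methanol (E1cB), moves the exocyclic alkene into conjugation and equilibrates C9 to the pseudo-equatorial 9β epimer, while the C11 epimers are inconsequential.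

**Step 9**
Reactants: 17 methyl 9β-(tert-butyldimethylsilyloxy)-11ξ-hydroxy-8-oxolindena-4,6-dien-12-oate
Product: 18 methyl 11ξ-acetoxy-9β-(tert-butyldimethylsilyloxy)-8-oxolindena-4,6-dien-12-oate
Conditions: Ac2O, DMAP, pyridine, 0 °C → rt
Reagents that add atoms: acetic anhydride CC(=O)OC(C)=O
Why: DMAP-catalysed acylation turns the tertiary hydroxyl into a leaving group for the later vinylogous elimination, and no other free hydroxyl is present; esterification.

**Step 10**
Reactants: 18 methyl 11ξ-acetoxy-9β-(tert-butyldimethylsilyloxy)-8-oxolindena-4,6-dien-12-oate (2 equiv)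
Product: 20 9,9′-bis-O-(tert-butyldimethylsilyl)cycloshizukaol A, via triene 19 (not isolated)
Conditions: MgI2 (30 mol%), DBU (1.5 equiv), THF–CH2Cl2, −20 °C → rt, slow addition of 18 (final 0.02 M)
Reagents that add atoms: none
Why: Proposed new method: an iodide-relay, stepwise anionic head-to-tail [6+6] cyclodimerisation. Mg2+/DBU soft enolisation at C15 expels acetate (vinylogous E1cB) to give triene 19. Iodide then adds 1,8 to C15, giving a magnesium ester trienolate in which chelation between the enolate oxygen and the C8 ketone holds the ester syn to C8. C11 of this trienolate adds 1,8 to C15 of a second triene from the open α-face (the β-face carries C14, the cyclopropane CH2 and the 9-silyloxy group). The new trienolate closes the 12-membered ring by SN2 at the allylic iodide, again through its α-face, and releases iodide, so both C11 quaternary centres are set R under substrate control. The polar C11-nucleophile/C15-electrophile pairing dictates head-to-tail regiochemistry. Closest known chemistry: MgI2-catalysed ring expansions of activated cyclopropanes (iodide opening, C–C bond formation, ring closure with loss of iodide), halo-Michael/aldol reactions and vinylogous Michael additions.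

**Step 11**
Reactants: 20 9,9′-bis-O-(tert-butyldimethylsilyl)cycloshizukaol A
Product: 21 cycloshizukaol A
Conditions: HF·pyridine, pyridine, THF, 0 °C → rt
Reagents that add atoms: none
Why: Buffered acidic fluoride cleaves the two secondary silyl ethers without the base that could reverse the vinylogous Michael bonds or epimerise C9; desilylation.

**Compound list**
1 | (R)-4-hydroxycyclohex-2-en-1-one | O=C1C=C[C@H](O)CC1 | starting material
2 | (R)-4-oxocyclohex-2-en-1-yl methanesulfonate | O=C1C=C[C@H](OS(C)(=O)=O)CC1 | intermediate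
3 | lithium (R)-4-(methanesulfonyloxy)cyclohexa-1,5-dien-1-olate | [Li]OC1=CC[C@@H](OS(C)(=O)=O)C=C1 | intermediate
4 | (1S,5S)-bicyclo[3.1.0]hex-3-en-2-one | O=C1C=C[C@@H]2C[C@H]12 | intermediate
5 | lithium (1S,4S,5S)-4-methylbicyclo[3.1.0]hex-2-en-2-olate (methyl trans to the cyclopropane CH2) | [Li]OC1=C[C@@H](C)[C@@H]2C[C@H]12 | intermediate
6 | (1S,5R)-4-methylbicyclo[3.1.0]hex-3-en-2-one | O=C1C=C(C)[C@@H]2C[C@H]12 | intermediate
7 | (E)-4-methoxybut-3-en-2-one | CO/C=C/C(C)=O | starting material
8 | potassium (E)-4-methoxybuta-1,3-dien-2-olate | CO/C=C/C(=C)O[K] | intermediate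
9 | potassium (E)-4-methoxy-2-oxobut-3-en-1-olate | CO/C=C/C(=O)CO[K] | intermediate
10 | (E)-1-[(tert-butyldimethylsilyl)oxy]-4-methoxybut-3-en-2-one | CO/C=C/C(=O)CO[Si](C)(C)C(C)(C)C | intermediate
11 | (1Z,3E)-1,2-bis[(tert-butyldimethylsilyl)oxy]-4-methoxybuta-1,3-diene | CO/C=C/C(O[Si](C)(C)C(C)(C)C)=C/O[Si](C)(C)C(C)(C)C | intermediate
12 | 8,9β-bis(TBSO)-6ξ-methoxy-5βH-11,12,13,15-tetranorlinden-7-en-4-one (cyclopropane CH2 β, 10β-Me, cis-fused) | O=C1[C@H]2C(OC)C=C(O[Si](C)(C)C(C)(C)C)[C@H](O[Si](C)(C)C(C)(C)C)[C@@]2(C)[C@@H]2C[C@H]12 | intermediate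
13 | 8,9β-bis(TBSO)-6ξ-methoxy-5βH-11,12,13-trinorlindena-4(15),7-diene | C=C1[C@H]2C(OC)C=C(O[Si](C)(C)C(C)(C)C)[C@H](O[Si](C)(C)C(C)(C)C)[C@@]2(C)[C@@H]2C[C@H]12 | intermediate
14 | methyl pyruvate | CC(=O)C(=O)OC | starting material
15 | methyl 9β-(TBSO)-11ξ-hydroxy-6ξ-methoxy-8-oxo-5βH,7ξH-linden-4(15)-en-12-oate | C=C1[C@H]2C(OC)C(C(C)(O)C(=O)OC)C(=O)[C@H](O[Si](C)(C)C(C)(C)C)[C@@]2(C)[C@@H]2C[C@H]12 | intermediate
16 | methyl 9β-(TBSO)-11ξ-hydroxy-8-oxo-5βH-lindena-4(15),6-dien-12-oate | C=C1[C@H]2C=C(C(C)(O)C(=O)OC)C(=O)[C@H](O[Si](C)(C)C(C)(C)C)[C@@]2(C)[C@@H]2C[C@H]12 | intermediate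
17 | methyl 9β-(TBSO)-11ξ-hydroxy-8-oxolindena-4,6-dien-12-oate | CC1=C2C=C(C(C)(O)C(=O)OC)C(=O)[C@H](O[Si](C)(C)C(C)(C)C)[C@@]2(C)[C@@H]2C[C@H]12 | intermediate
18 | methyl 11ξ-acetoxy-9β-(TBSO)-8-oxolindena-4,6-dien-12-oate | CC1=C2C=C(C(C)(OC(C)=O)C(=O)OC)C(=O)[C@H](O[Si](C)(C)C(C)(C)C)[C@@]2(C)[C@@H]2C[C@H]12 | intermediate
19 | methyl (7(11)Z)-9β-(TBSO)-8-oxolindena-4(15),5,7(11)-trien-12-oate (E/Z interconvert under the conditions) | C=C1C2=C/C(=C(\C)C(=O)OC)C(=O)[C@H](O[Si](C)(C)C(C)(C)C)[C@@]2(C)[C@@H]2C[C@H]12 | intermediate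
20 | 9,9′-bis-O-(tert-butyldimethylsilyl)cycloshizukaol A | COC(=O)[C@]1(C)CC2=C3C=C(C(=O)[C@H](O[Si](C)(C)C(C)(C)C)[C@@]3(C)[C@@H]3C[C@H]23)[C@](C)(C(=O)OC)CC2=C3C=C1C(=O)[C@H](O[Si](C)(C)C(C)(C)C)[C@@]3(C)[C@@H]1C[C@H]21 | intermediate
21 | cycloshizukaol A (each half 1R,3S,9R,10S,11R) | COC(=O)[C@]1(C)CC2=C3C=C(C(=O)[C@H](O)[C@@]3(C)[C@@H]3C[C@H]23)[C@](C)(C(=O)OC)CC2=C3C=C1C(=O)[C@H](O)[C@@]3(C)[C@@H]1C[C@H]21 | target

**Step count:** 11 steps in total. Longest linear sequence: 9 steps (1, 2, 3, 6, 7, 8, 9, 10, 11); the diene branch is steps 4 and 5.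

**Three steps most likely to fail**

Step 2 (ring contraction). The allylic mesylate may aromatise to phenol or decompose before the dienolate closes. Fallback: make the cyclopropane by carbenoid chemistry instead of ring contraction. This fallback does not set out from a route compound; it bypasses 1–3 and starts from the commercial epoxide (S)-2-(but-3-en-1-yl)oxirane F1. Lithium 2,2,6,6-tetramethylpiperidide in t-BuOMe (α-lithiation and intramolecular cyclopropanation of the terminal epoxide, which retains the carbinol centre and places the cyclopropane trans to the hydroxyl) gives (1S,2S,5R)-bicyclo[3.1.0]hexan-2-ol F2. IBX in DMSO at 70 °C oxidises the alcohol and dehydrogenates the ketone, and the route is rejoined at 4.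

Step 6 (annulation). The β,β-disubstituted enone may be too unreactive, or the silyl Lewis acid may open the cyclopropyl enone toward a cresol. Fallback: activate the acceptor as its α-bromo enone so that a mild catalyst suffices. Setting out from 6, bromine in CH2Cl2 gives 3,4-dibromo-4-methylbicyclo[3.1.0]hexan-2-one F3, which is not isolated, and triethylamine removes HBr to give (1S,5R)-3-bromo-4-methylbicyclo[3.1.0]hex-3-en-2-one F4. This more electrophilic enone is annulated with 11 (ZnBr2 or toluene at 60 °C) to the 5β-bromo analogue of 12, 5β-bromo-8,9β-bis(TBSO)-6ξ-methoxy-11,12,13,15-tetranorlinden-7-en-4-one F5. Bu3SnH/AIBN removes the bromine (hydrogen is delivered to the cis-fused radical), and the route is rejoined at 12.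

Step 10 (the proposed dimerisation). Iodide turnover may fail, or oligomers and [4+2] dimers of the triene may dominate. Fallback with known reactions: a stepwise union in which thiophenol stands in for iodide as an isolable placeholder. Setting out from 18, DBU and PhSH (elimination to 19, then thia-Michael 1,8-addition) give methyl 9β-(TBSO)-8-oxo-15-(phenylsulfanyl)lindena-4,6-dien-12-oate F6. Its lithium trienolate (LiHMDS, THF, −78 °C) is added 1,8 to a cold solution of triene 19 (made separately from 18 with DBU) and protonated; this forms the first C11–C15′ bond with the same α-face, chelate-controlled sense and gives the open-chain dimer sulfide F7. MeI/NaI in DMF converts the allylic sulfide by alkylative desulfurisation into the open-chain dimer allylic iodide F8. KHMDS in THF at high dilution (1 mM, −78 → 0 °C) closes the ring by intramolecular enolate alkylation, and the route is rejoined at 20.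

**Further compounds**
F1 | step 2 | (S)-2-(but-3-en-1-yl)oxirane | C=CCC[C@H]1CO1
F2 | step 2 | (1S,2S,5R)-bicyclo[3.1.0]hexan-2-ol | O[C@H]1CC[C@@H]2C[C@H]12
F3 | step 6 | (1S,5R)-3,4-dibromo-4-methylbicyclo[3.1.0]hexan-2-one (bromide epimers) | O=C1C(Br)C(C)(Br)[C@@H]2C[C@H]12
F4 | step 6 | (1S,5R)-3-bromo-4-methylbicyclo[3.1.0]hex-3-en-2-one | O=C1C(Br)=C(C)[C@@H]2C[C@H]12
F5 | step 6 | 5β-bromo-8,9β-bis(TBSO)-6ξ-methoxy-11,12,13,15-tetranorlinden-7-en-4-one | O=C1[C@@]2(Br)C(OC)C=C(O[Si](C)(C)C(C)(C)C)[C@H](O[Si](C)(C)C(C)(C)C)[C@@]2(C)[C@@H]2C[C@H]12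
F6 | step 10 | methyl 9β-(TBSO)-8-oxo-15-(phenylsulfanyl)-11ξH-lindena-4,6-dien-12-oate | c1ccccc1SCC1=C2C=C(C(C)C(=O)OC)C(=O)[C@H](O[Si](C)(C)C(C)(C)C)[C@@]2(C)[C@@H]2C[C@H]12
F7 | step 10 | open-chain dimer sulfide (one C11–C15′ bond, 11R; 15-SPh on the first unit; 11′ξ-H on the second) | c1ccccc1SCC2=C3C=C(C(=O)[C@H](O[Si](C)(C)C(C)(C)C)[C@@]3(C)[C@@H]3C[C@H]23)[C@](C)(C(=O)OC)CC2=C3C=C(C(C)C(=O)OC)C(=O)[C@H](O[Si](C)(C)C(C)(C)C)[C@@]3(C)[C@@H]4C[C@H]24
F8 | step 10 | open-chain dimer allylic iodide (15-iodo analogue of F7) | ICC2=C3C=C(C(=O)[C@H](O[Si](C)(C)C(C)(C)C)[C@@]3(C)[C@@H]3C[C@H]23)[C@](C)(C(=O)OC)CC2=C3C=C(C(C)C(=O)OC)C(=O)[C@H](O[Si](C)(C)C(C)(C)C)[C@@]3(C)[C@@H]4C[C@H]24
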